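**Retrosynthetic overview**

1. C40 = C15 + C10 + C15': two Wittig olefinations (C11=C12, then C11'=C12') join the two dihydrofuranyl-butenyl phosphonium salts to (2E,4E,6E)-2,7-dimethylocta-2,4,6-trienedial.
2. Feature used: in each 2,5-dihydrofuran ring (O, C5, C6, C7, C8) the C6=C7 alkene lies between the two oxygen-bearing stereocentres C5 and C8. The ring is therefore cut at C6=C7 to an acyclic C5–O–C8 bis-alkenyl ether, closed by ring-closing metathesis of the C8 vinyl group onto a C6 exocyclic methylene.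
3. The C8–O bond comes from a ligand-controlled iridium allylic etherification of the tertiary cuprous alkoxide with one common dienyl carbonate. C5 is set earlier by Sharpless epoxidation of a cyclogeraniol and Wharton transposition (D-tartrate for the unprimed ring, L-tartrate for the primed ring); this replaces methylenation of a ketone lying between two fully substituted carbons.
4. Ring order: the cyclohexane rings are bought (β-cyclocitral; (4R,6R)-actinol, inverted at C3' by Mitsunobu reaction); unprimed dihydrofuran in step 10, primed dihydrofuran in step 24; the polyene is built last.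

Key step: step 10

Remark on numbering: carotenoid numbering is used and the hydroxylated half is primed; the target is (5R,8S) in the unprimed ring (C5 methyl and C8 side chain cis) and (3'R,5'S,8'S) in the primed ring (trans).

Assumption: the iridium catalyst from the (Sa,S,S)-phosphoramidite is taken to deliver the alkoxide to the allyl face that gives the 8S ether; should it give 8R, the (Ra,R,R)-ligand is used in steps 9 and 23 with no other change.

**Part A – common dienyl carbonate**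

Step 1
Reactants: 1 (E)-3-methylpent-2-en-4-yn-1-ol
Product: 2 tert-butyl(dimethyl){[(E)-3-methylpent-2-en-4-yn-1-yl]oxy}silane
Conditions: t-BuMe2SiCl, imidazole, DMF, 0 °C to rt
Reagents that add atoms: tert-butyldimethylsilyl chloride, CC(C)(C)[Si](C)(C)Cl
Why: Imidazole-assisted silylation of the primary allylic alcohol is routine and leaves the terminal alkyne and the E alkene untouched.

Step 2
Reactants: 2 tert-butyl(dimethyl){[(E)-3-methylpent-2-en-4-yn-1-yl]oxy}silane
Product: 4 (E)-6-{[tert-butyl(dimethyl)silyl]oxy}-4-methylhex-4-en-2-yn-1-ol, via lithium acetylide 3 (not isolated)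
Conditions: n-BuLi, THF, −78 °C; (CH2O)n, −78 °C to rt; H2O
Reagents that add atoms: n-butyllithium, [Li]CCCC (lithium held by 3 only); paraformaldehyde as formaldehyde, C=O
Why: Deprotonation of the terminal alkyne and 1,2-addition of the acetylide to formaldehyde is a standard hydroxymethylation that adds the carbon later lost as ethene.

Step 3
Reactants: 4 (E)-6-{[tert-butyl(dimethyl)silyl]oxy}-4-methylhex-4-en-2-yn-1-ol
Product: 5 (2E,4E)-6-{[tert-butyl(dimethyl)silyl]oxy}-4-methylhexa-2,4-dien-1-ol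
Conditions: NaAlH2(OCH2CH2OMe)2, THF, 0 °C; aqueous sodium potassium tartrate
Reagents that add atoms: none
Why: Hydroxyl-directed trans-hydroalumination of the propargylic alcohol followed by protonolysis should give the 2E allylic alcohol, with the existing 4E alkene and the silyl ether unaffected.

Step 4
Reactants: 5 (2E,4E)-6-{[tert-butyl(dimethyl)silyl]oxy}-4-methylhexa-2,4-dien-1-ol
Product: 6 tert-butyl (2E,4E)-6-{[tert-butyl(dimethyl)silyl]oxy}-4-methylhexa-2,4-dien-1-yl carbonate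
Conditions: Boc2O, Bu4NHSO4 (cat.), aq NaOH, CH2Cl2, 0 °C to rt
Reagents that add atoms: di-tert-butyl dicarbonate, CC(C)(C)OC(=O)OC(=O)OC(C)(C)C
Why: Phase-transfer O-acylation gives the linear allylic tert-butyl carbonate, whose leaving group releases only tert-butoxide in step 9.

**Part B – unprimed half**

Step 5
Reactants: 7 β-cyclocitral
Product: 8 β-cyclogeraniol
Conditions: NaBH4, MeOH, 0 °C
Reagents that add atoms: none
Why: Borohydride 1,2-reduction of the hindered enal gives the allylic alcohol needed for directed epoxidation.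

Step 6
Reactants: 8 β-cyclogeraniol
Product: 9 [(1R,6R)-2,2,6-trimethyl-7-oxabicyclo[4.1.0]heptan-1-yl]methanol
Conditions: Ti(OiPr)4 (0.2 equiv), D-(−)-diethyl tartrate (0.25 equiv), t-BuOOH, 4 Å MS, CH2Cl2, −20 °C
Reagents that add atoms: tert-butyl hydroperoxide, CC(C)(C)OO
Why: Sharpless asymmetric epoxidation: the titanium tartrate complex binds the allylic hydroxyl and delivers oxygen to one face of the tetrasubstituted C5=C6 alkene, and D-(−)-tartrate is chosen so that C5 becomes R.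

Step 7
Reactants: 9 [(1R,6R)-2,2,6-trimethyl-7-oxabicyclo[4.1.0]heptan-1-yl]methanol
Product: 10 (1S,6R)-2,2,6-trimethyl-7-oxabicyclo[4.1.0]heptane-1-carbaldehyde
Conditions: Dess–Martin periodinane, CH2Cl2, 0 °C to rt
Reagents that add atoms: none
Why: Dess–Martin oxidation of the primary alcohol gives the epoxy aldehyde, which cannot epimerise or eliminate because its α carbon is fully substituted.

Step 8
Reactants: 10 (1S,6R)-2,2,6-trimethyl-7-oxabicyclo[4.1.0]heptane-1-carbaldehyde
Product: 12 (1R)-1,3,3-trimethyl-2-methylidenecyclohexan-1-ol, via epoxy hydrazone 11 (not isolated)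
Conditions: N2H4·H2O, AcOH (cat.), MeOH, 0 °C to rt
Reagents that add atoms: hydrazine hydrate, NN.O (its nitrogen atoms are held by 11 only and leave as N2)
Why: Wharton transposition: the hydrazone opens the epoxide at C6–O to an alkenyl diazene that loses N2, leaving the C6 exocyclic methylene and the C5 tertiary alcohol, and C5 keeps its configuration because the C5–O bond is never broken.

Step 9
Reactants: 12 (1R)-1,3,3-trimethyl-2-methylidenecyclohexan-1-ol; 6 tert-butyl (2E,4E)-6-{[tert-butyl(dimethyl)silyl]oxy}-4-methylhexa-2,4-dien-1-yl carbonate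
Product: 15 tert-butyl(dimethyl){[(2E,4S)-3-methyl-4-{[(1R)-1,3,3-trimethyl-2-methylidenecyclohexyl]oxy}hexa-2,5-dien-1-yl]oxy}silane, via lithium alkoxide 13 (not isolated), via cuprous alkoxide 14 (not isolated)
Conditions: n-BuLi, THF, 0 °C; CuI, rt; then 6 (1.5 equiv), [Ir(cod)Cl]2 (2 mol%), (Sa,S,S)-O,O'-(1,1'-binaphthalene-2,2'-diyl) N,N-bis(1-phenylethyl)phosphoramidite (4 mol%, catalyst pre-activated with n-PrNH2), THF, rt
Reagents that add atoms: n-butyllithium, [Li]CCCC (lithium held by 13 only); copper iodide CuI, [Cu]I (copper held by 14 only)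
Why: Iridium-catalysed allylic etherification with a cuprous alkoxide: the cyclometalated iridium–phosphoramidite ionises the linear carbonate to an allyl complex, the soft alkoxide 14 attacks the substituted terminus C8 (branched selectivity typical of this catalyst class) anti to the metal, and the ligand, not the remote C5 centre, fixes C8 as S.

Step 10
Reactants: 15 tert-butyl(dimethyl){[(2E,4S)-3-methyl-4-{[(1R)-1,3,3-trimethyl-2-methylidenecyclohexyl]oxy}hexa-2,5-dien-1-yl]oxy}silane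
Product: 16 tert-butyl(dimethyl){[(2E)-3-[(2S,7aR)-4,4,7a-trimethyl-2,4,5,6,7,7a-hexahydro-1-benzofuran-2-yl]but-2-en-1-yl]oxy}silane
Conditions: second-generation Hoveyda–Grubbs catalyst RuCl2(H2IMes)(=CH-C6H4-2-OiPr) (10 mol%), 1,4-benzoquinone (10 mol%), toluene (0.005 M), 80 °C, argon sparge
Reagents that add atoms: none
Why: The ruthenium benzylidene first exchanges with the unhindered C7 vinyl group of 15, the new alkylidene adds across the C6 exocyclic methylene in an intramolecular [2+2] cycloaddition, and cycloreversion of the ruthenacyclobutane gives the C6=C7 bond and a ruthenium methylidene that turns over with loss of ethene. The closest known reaction is ring-closing olefin metathesis of allyl ethers to 2,5-dihydrofurans, here onto a 1,1-disubstituted alkene so that a trisubstituted ring alkene results. The dihydrofuran ring (O, C5, C6, C7, C8) is closed through its C6=C7 bond as a five-membered ring, the most favourable size in metathesis. No stereocentre is formed: C5 and C8 come unchanged from 15, so the cis relation of the C5 methyl and the C8 side chain is fixed before the ring exists. The step needs site selectivity for the C6 methylene over the C9=C10 alkene and over intermolecular metathesis; closure onto C9 or C10 would give a three- or four-membered ring, C6 lies between two fully substituted carbons and can be reached only intramolecularly, and high dilution with removal of ethene suppresses dimerisation at C7. The quinone additive is there to suppress ruthenium hydride migration of the allyl ether double bond at this temperature.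

Step 11
Reactants: 16 tert-butyl(dimethyl){[(2E)-3-[(2S,7aR)-4,4,7a-trimethyl-2,4,5,6,7,7a-hexahydro-1-benzofuran-2-yl]but-2-en-1-yl]oxy}silane
Product: 17 (2E)-3-[(2S,7aR)-4,4,7a-trimethyl-2,4,5,6,7,7a-hexahydro-1-benzofuran-2-yl]but-2-en-1-ol
Conditions: Bu4NF, THF, 0 °C
Reagents that add atoms: none
Why: Fluoride-induced desilylation frees the primary allylic alcohol under non-acidic conditions, which keeps the acid-labile doubly allylic C8–O bond intact.

Step 12
Reactants: 17 (2E)-3-[(2S,7aR)-4,4,7a-trimethyl-2,4,5,6,7,7a-hexahydro-1-benzofuran-2-yl]but-2-en-1-ol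
Product: 19 triphenyl{(2E)-3-[(2S,7aR)-4,4,7a-trimethyl-2,4,5,6,7,7a-hexahydro-1-benzofuran-2-yl]but-2-en-1-yl}phosphonium bromide, via allylic bromide 18 (not isolated)
Conditions: CBr4, PPh3, 2,6-lutidine, CH2Cl2, −20 °C; then PPh3 (1.5 equiv), rt
Reagents that add atoms: carbon tetrabromide, BrC(Br)(Br)Br; triphenylphosphine, c1ccc(cc1)P(c1ccccc1)c1ccccc1
Why: Appel bromination (SN2 at C11 through the alkoxyphosphonium ion, no acid) followed in the same flask by quaternisation of PPh3 by the primary allylic bromide should give the salt with the 9E geometry and C8 untouched.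

Step 13
Reactants: 19 triphenyl{(2E)-3-[(2S,7aR)-4,4,7a-trimethyl-2,4,5,6,7,7a-hexahydro-1-benzofuran-2-yl]but-2-en-1-yl}phosphonium bromide; 20 (2E,4E,6E)-2,7-dimethylocta-2,4,6-trienedial (3 equiv)
Product: 22 (2E,4E,6E,8E,10E)-2,7-dimethyl-11-[(2S,7aR)-4,4,7a-trimethyl-2,4,5,6,7,7a-hexahydro-1-benzofuran-2-yl]dodeca-2,4,6,8,10-pentaenal, via phosphonium ylide 21 (not isolated)
Conditions: 1,2-epoxybutane/EtOH, reflux, dark, argon
Reagents that add atoms: none
Why: Wittig olefination under neutral conditions (bromide opens the epoxide and the alkoxide formed makes the ylide) forms C11=C12 at one formyl group of the excess dialdehyde, the mono-adduct being a less electrophilic polyenal, and the heating should equilibrate the hindered 11Z isomer to 11E.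

**Part C – primed half**

Step 14
Reactants: 23 (4R,6R)-4-hydroxy-2,2,6-trimethylcyclohexan-1-one
Product: 24 (1S,3R)-3,5,5-trimethyl-4-oxocyclohexyl 4-nitrobenzoate
Conditions: 4-nitrobenzoic acid, PPh3, diisopropyl azodicarboxylate, THF, 0 °C to rt
Reagents that add atoms: 4-nitrobenzoic acid, OC(=O)c1ccc(cc1)[N+](=O)[O-]
Why: Mitsunobu reaction: SN2 displacement of the axial alkoxyphosphonium group by the carboxylate inverts the carbinol carbon from R to S, which is the configuration needed at C3'.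

Step 15
Reactants: 24 (1S,3R)-3,5,5-trimethyl-4-oxocyclohexyl 4-nitrobenzoate
Product: 25 (4S,6R)-4-hydroxy-2,2,6-trimethylcyclohexan-1-one
Conditions: K2CO3 (cat.), MeOH, rt
Reagents that add atoms: none
Why: Base-catalysed transesterification frees the alcohol; the cis ketone is the more stable C6 epimer and C6 is in any case flattened in step 17.

Step 16
Reactants: 25 (4S,6R)-4-hydroxy-2,2,6-trimethylcyclohexan-1-one
Product: 26 (4S,6R)-2,2,6-trimethyl-4-{[tri(propan-2-yl)silyl]oxy}cyclohexan-1-one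
Conditions: i-Pr3SiCl, imidazole, DMF, 40 °C
Reagents that add atoms: triisopropylsilyl chloride, CC(C)[Si](Cl)(C(C)C)C(C)C
Why: Silylation of the secondary alcohol with the bulky triisopropylsilyl group, chosen so that it outlasts the later fluoride cleavage of the primary silyl ether in step 25.

Step 17
Reactants: 26 (4S,6R)-2,2,6-trimethyl-4-{[tri(propan-2-yl)silyl]oxy}cyclohexan-1-one
Product: 28 (4S)-2,6,6-trimethyl-4-{[tri(propan-2-yl)silyl]oxy}cyclohex-1-en-1-yl trifluoromethanesulfonate, via potassium enolate 27 (not isolated)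
Conditions: KN(SiMe3)2, THF, −78 °C; PhNTf2, −78 °C to 0 °C
Reagents that add atoms: potassium bis(trimethylsilyl)amide, C[Si](C)(C)N([K])[Si](C)(C)C (potassium held by 27 only); N-phenylbis(trifluoromethanesulfonimide), O=S(=O)(N(c1ccccc1)S(=O)(=O)C(F)(F)F)C(F)(F)F
Why: The ketone can enolise only toward the methyl-bearing carbon because the other α carbon is quaternary, so the tetrasubstituted enolate forms regiospecifically and is O-sulfonylated.

Step 18
Reactants: 28 (4S)-2,6,6-trimethyl-4-{[tri(propan-2-yl)silyl]oxy}cyclohex-1-en-1-yl trifluoromethanesulfonate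
Product: 29 methyl (4S)-2,6,6-trimethyl-4-{[tri(propan-2-yl)silyl]oxy}cyclohex-1-ene-1-carboxylate
Conditions: Pd(PPh3)4 (5 mol%), CO (1 atm), MeOH, Et3N, DMF, 70 °C
Reagents that add atoms: carbon monoxide, [C-]#[O+]; methanol, CO
Why: Palladium-catalysed alkoxycarbonylation (oxidative addition of the enol triflate, CO insertion, methanolysis of the acylpalladium species) installs C7 as an ester.

Step 19
Reactants: 29 methyl (4S)-2,6,6-trimethyl-4-{[tri(propan-2-yl)silyl]oxy}cyclohex-1-ene-1-carboxylate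
Product: 30 [(4S)-2,6,6-trimethyl-4-{[tri(propan-2-yl)silyl]oxy}cyclohex-1-en-1-yl]methanol
Conditions: i-Bu2AlH, CH2Cl2, −78 °C to 0 °C; aqueous sodium potassium tartrate
Reagents that add atoms: none
Why: Hydride reduction of the conjugated ester gives the allylic alcohol and does not touch the silyl ether.

Step 20
Reactants: 30 [(4S)-2,6,6-trimethyl-4-{[tri(propan-2-yl)silyl]oxy}cyclohex-1-en-1-yl]methanol
Product: 31 [(1S,4R,6S)-2,2,6-trimethyl-4-{[tri(propan-2-yl)silyl]oxy}-7-oxabicyclo[4.1.0]heptan-1-yl]methanol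
Conditions: Ti(OiPr)4 (0.2 equiv), L-(+)-diethyl tartrate (0.25 equiv), t-BuOOH, 4 Å MS, CH2Cl2, −20 °C
Reagents that add atoms: tert-butyl hydroperoxide, CC(C)(C)OO
Why: Sharpless asymmetric epoxidation with L-(+)-tartrate delivers oxygen to the face anti to the 3'-silyloxy group, which is also the sterically preferred face, and so sets C5' as S.

Step 21
Reactants: 31 [(1S,4R,6S)-2,2,6-trimethyl-4-{[tri(propan-2-yl)silyl]oxy}-7-oxabicyclo[4.1.0]heptan-1-yl]methanol
Product: 32 (1R,4R,6S)-2,2,6-trimethyl-4-{[tri(propan-2-yl)silyl]oxy}-7-oxabicyclo[4.1.0]heptane-1-carbaldehyde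
Conditions: Dess–Martin periodinane, CH2Cl2, 0 °C to rt
Reagents that add atoms: none
Why: Dess–Martin oxidation as in step 7; the aldehyde has no α hydrogen.

Step 22
Reactants: 32 (1R,4R,6S)-2,2,6-trimethyl-4-{[tri(propan-2-yl)silyl]oxy}-7-oxabicyclo[4.1.0]heptane-1-carbaldehyde
Product: 34 (1S,5R)-1,3,3-trimethyl-2-methylidene-5-{[tri(propan-2-yl)silyl]oxy}cyclohexan-1-ol, via epoxy hydrazone 33 (not isolated)
Conditions: N2H4·H2O, AcOH (cat.), MeOH, 0 °C to rt
Reagents that add atoms: hydrazine hydrate, NN.O (its nitrogen atoms are held by 33 only and leave as N2)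
Why: Wharton transposition as in step 8, with the C5'–O bond and hence the C5' configuration retained.

Step 23
Reactants: 34 (1S,5R)-1,3,3-trimethyl-2-methylidene-5-{[tri(propan-2-yl)silyl]oxy}cyclohexan-1-ol; 6 tert-butyl (2E,4E)-6-{[tert-butyl(dimethyl)silyl]oxy}-4-methylhexa-2,4-dien-1-yl carbonate
Product: 37 tert-butyl(dimethyl){[(2E,4S)-3-methyl-4-{[(1S,5R)-1,3,3-trimethyl-2-methylidene-5-{[tri(propan-2-yl)silyl]oxy}cyclohexyl]oxy}hexa-2,5-dien-1-yl]oxy}silane, via lithium alkoxide 35 (not isolated), via cuprous alkoxide 36 (not isolated)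
Conditions: n-BuLi, THF, 0 °C; CuI, rt; then 6 (1.5 equiv), [Ir(cod)Cl]2 (2 mol%), (Sa,S,S)-O,O'-(1,1'-binaphthalene-2,2'-diyl) N,N-bis(1-phenylethyl)phosphoramidite (4 mol%, catalyst pre-activated with n-PrNH2), THF, rt
Reagents that add atoms: n-butyllithium, [Li]CCCC (lithium held by 35 only); copper iodide CuI, [Cu]I (copper held by 36 only)
Why: The same iridium-catalysed allylic etherification as in step 9 with the same ligand enantiomer, so catalyst control again makes C8' S although C5' is now of opposite configuration, which leads to the trans-disposed ring.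

Step 24
Reactants: 37 tert-butyl(dimethyl){[(2E,4S)-3-methyl-4-{[(1S,5R)-1,3,3-trimethyl-2-methylidene-5-{[tri(propan-2-yl)silyl]oxy}cyclohexyl]oxy}hexa-2,5-dien-1-yl]oxy}silane
Product: 38 tert-butyl(dimethyl){[(2E)-3-[(2S,6R,7aS)-4,4,7a-trimethyl-6-{[tri(propan-2-yl)silyl]oxy}-2,4,5,6,7,7a-hexahydro-1-benzofuran-2-yl]but-2-en-1-yl]oxy}silane
Conditions: second-generation Hoveyda–Grubbs catalyst RuCl2(H2IMes)(=CH-C6H4-2-OiPr) (10 mol%), 1,4-benzoquinone (10 mol%), toluene (0.005 M), 80 °C, argon sparge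
Reagents that add atoms: none
Why: Ring-closing metathesis as in step 10 closes the primed dihydrofuran at C6'=C7' with loss of ethene; no stereocentre is formed and the remote silyl ethers are inert.

Step 25
Reactants: 38 tert-butyl(dimethyl){[(2E)-3-[(2S,6R,7aS)-4,4,7a-trimethyl-6-{[tri(propan-2-yl)silyl]oxy}-2,4,5,6,7,7a-hexahydro-1-benzofuran-2-yl]but-2-en-1-yl]oxy}silane
Product: 39 (2E)-3-[(2S,6R,7aS)-4,4,7a-trimethyl-6-{[tri(propan-2-yl)silyl]oxy}-2,4,5,6,7,7a-hexahydro-1-benzofuran-2-yl]but-2-en-1-ol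
Conditions: Bu4NF (1.1 equiv), THF, 0 °C
Reagents that add atoms: none
Why: Fluoride should cleave the unhindered primary allylic tert-butyldimethylsilyl ether much faster than the hindered secondary triisopropylsilyl ether, which gives the selective desilylation.

Step 26
Reactants: 39 (2E)-3-[(2S,6R,7aS)-4,4,7a-trimethyl-6-{[tri(propan-2-yl)silyl]oxy}-2,4,5,6,7,7a-hexahydro-1-benzofuran-2-yl]but-2-en-1-ol
Product: 41 triphenyl{(2E)-3-[(2S,6R,7aS)-4,4,7a-trimethyl-6-{[tri(propan-2-yl)silyl]oxy}-2,4,5,6,7,7a-hexahydro-1-benzofuran-2-yl]but-2-en-1-yl}phosphonium bromide, via allylic bromide 40 (not isolated)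
Conditions: CBr4, PPh3, 2,6-lutidine, CH2Cl2, −20 °C; then PPh3 (1.5 equiv), rt
Reagents that add atoms: carbon tetrabromide, BrC(Br)(Br)Br; triphenylphosphine, c1ccc(cc1)P(c1ccccc1)c1ccccc1
Why: Appel bromination and in-flask quaternisation as in step 12, with the protected 3'-oxygen unable to interfere.

**Part D – union**

Step 27
Reactants: 41 triphenyl{(2E)-3-[(2S,6R,7aS)-4,4,7a-trimethyl-6-{[tri(propan-2-yl)silyl]oxy}-2,4,5,6,7,7a-hexahydro-1-benzofuran-2-yl]but-2-en-1-yl}phosphonium bromide; 22 (2E,4E,6E,8E,10E)-2,7-dimethyl-11-[(2S,7aR)-4,4,7a-trimethyl-2,4,5,6,7,7a-hexahydro-1-benzofuran-2-yl]dodeca-2,4,6,8,10-pentaenal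
Product: 43 (5R,8S,3'R,5'S,8'S)-5,8:5',8'-diepoxy-5,8,5',8'-tetrahydro-3'-{[tri(propan-2-yl)silyl]oxy}-β,β-carotene, via phosphonium ylide 42 (not isolated)
Conditions: 1,2-epoxybutane/EtOH, reflux, dark, argon
Reagents that add atoms: none
Why: Second Wittig olefination under the same neutral conditions forms C11'=C12', and heating should again convert the hindered 11'Z isomer to the all-E polyene.

Step 28
Reactants: 43 (5R,8S,3'R,5'S,8'S)-5,8:5',8'-diepoxy-5,8,5',8'-tetrahydro-3'-{[tri(propan-2-yl)silyl]oxy}-β,β-carotene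
Product: 44 (5R,8S,3'R,5'S,8'S)-5,8:5',8'-diepoxy-5,8,5',8'-tetrahydro-β,β-caroten-3'-ol (all-E)
Conditions: Bu4NF, THF, rt, dark, argon
Reagents that add atoms: none
Why: Fluoride removes the secondary silyl ether without acid, so the polyene and both doubly allylic C8–O bonds should survive and the all-E target can be purified by crystallisation.

**Compound list**

1 | (E)-3-methylpent-2-en-4-yn-1-ol | C#C/C(C)=C/CO | starting material
2 | tert-butyl(dimethyl){[(E)-3-methylpent-2-en-4-yn-1-yl]oxy}silane | C#C/C(C)=C/CO[Si](C)(C)C(C)(C)C | intermediate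
3 | lithium acetylide of 2 | [Li]C#C/C(C)=C/CO[Si](C)(C)C(C)(C)C | intermediate (not isolated)
4 | (E)-6-{[tert-butyl(dimethyl)silyl]oxy}-4-methylhex-4-en-2-yn-1-ol | OCC#C/C(C)=C/CO[Si](C)(C)C(C)(C)C | intermediate
5 | (2E,4E)-6-{[tert-butyl(dimethyl)silyl]oxy}-4-methylhexa-2,4-dien-1-ol | OC/C=C/C(C)=C/CO[Si](C)(C)C(C)(C)C | intermediate
6 | tert-butyl (2E,4E)-6-{[tert-butyl(dimethyl)silyl]oxy}-4-methylhexa-2,4-dien-1-yl carbonate | CC(C)(C)OC(=O)OC/C=C/C(C)=C/CO[Si](C)(C)C(C)(C)C | intermediate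
7 | β-cyclocitral (2,6,6-trimethylcyclohex-1-ene-1-carbaldehyde) | CC1=C(C=O)C(C)(C)CCC1 | starting material
8 | β-cyclogeraniol ((2,6,6-trimethylcyclohex-1-en-1-yl)methanol) | CC1=C(CO)C(C)(C)CCC1 | intermediate
9 | [(1R,6R)-2,2,6-trimethyl-7-oxabicyclo[4.1.0]heptan-1-yl]methanol | C[C@@]12CCCC(C)(C)[C@]1(CO)O2 | intermediate
10 | (1S,6R)-2,2,6-trimethyl-7-oxabicyclo[4.1.0]heptane-1-carbaldehyde | C[C@@]12CCCC(C)(C)[C@]1(C=O)O2 | intermediate
11 | hydrazone of 10 | C[C@@]12CCCC(C)(C)[C@]1(C=NN)O2 | intermediate (not isolated)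
12 | (1R)-1,3,3-trimethyl-2-methylidenecyclohexan-1-ol | C=C1C(C)(C)CCC[C@@]1(C)O | intermediate
13 | lithium alkoxide of 12 | C=C1C(C)(C)CCC[C@@]1(C)O[Li] | intermediate (not isolated)
14 | cuprous alkoxide of 12 | C=C1C(C)(C)CCC[C@@]1(C)O[Cu] | intermediate (not isolated)
15 | tert-butyl(dimethyl){[(2E,4S)-3-methyl-4-{[(1R)-1,3,3-trimethyl-2-methylidenecyclohexyl]oxy}hexa-2,5-dien-1-yl]oxy}silane | CC(C)(C)[Si](C)(C)OC/C=C(\C)[C@H](C=C)O[C@]1(C)CCCC(C)(C)C1=C | intermediate
16 | tert-butyl(dimethyl){[(2E)-3-[(2S,7aR)-4,4,7a-trimethyl-2,4,5,6,7,7a-hexahydro-1-benzofuran-2-yl]but-2-en-1-yl]oxy}silane | CC(C)(C)[Si](C)(C)OC/C=C(\C)[C@@H]1C=C2C(C)(C)CCC[C@@]2(C)O1 | intermediate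
17 | (2E)-3-[(2S,7aR)-4,4,7a-trimethyl-2,4,5,6,7,7a-hexahydro-1-benzofuran-2-yl]but-2-en-1-ol | OC/C=C(\C)[C@@H]1C=C2C(C)(C)CCC[C@@]2(C)O1 | intermediate
18 | (2S,7aR)-2-[(2E)-4-bromobut-2-en-2-yl]-4,4,7a-trimethyl-2,4,5,6,7,7a-hexahydro-1-benzofuran | BrC/C=C(\C)[C@@H]1C=C2C(C)(C)CCC[C@@]2(C)O1 | intermediate (not isolated)
19 | triphenyl{(2E)-3-[(2S,7aR)-4,4,7a-trimethyl-2,4,5,6,7,7a-hexahydro-1-benzofuran-2-yl]but-2-en-1-yl}phosphonium bromide | [Br-].c1ccccc1[P+](c1ccccc1)(c1ccccc1)C/C=C(\C)[C@@H]1C=C2C(C)(C)CCC[C@@]2(C)O1 | intermediate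
20 | (2E,4E,6E)-2,7-dimethylocta-2,4,6-trienedial | O=C/C(C)=C/C=C/C=C(C)/C=O | starting material
21 | ylide of 19 | c1ccccc1[P+](c1ccccc1)(c1ccccc1)[CH-]/C=C(\C)[C@@H]1C=C2C(C)(C)CCC[C@@]2(C)O1 | intermediate (not isolated)
22 | (2E,4E,6E,8E,10E)-2,7-dimethyl-11-[(2S,7aR)-4,4,7a-trimethyl-2,4,5,6,7,7a-hexahydro-1-benzofuran-2-yl]dodeca-2,4,6,8,10-pentaenal | CC(/C=C/C=C(\C)[C@@H]1C=C2C(C)(C)CCC[C@@]2(C)O1)=C\C=C\C=C(C)\C=O | intermediate
23 | (4R,6R)-4-hydroxy-2,2,6-trimethylcyclohexan-1-one ((4R,6R)-actinol) | C[C@@H]1C[C@@H](O)CC(C)(C)C1=O | starting material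
24 | (1S,3R)-3,5,5-trimethyl-4-oxocyclohexyl 4-nitrobenzoate | C[C@@H]1C[C@H](OC(=O)c2ccc(cc2)[N+](=O)[O-])CC(C)(C)C1=O | intermediate
25 | (4S,6R)-4-hydroxy-2,2,6-trimethylcyclohexan-1-one | C[C@@H]1C[C@H](O)CC(C)(C)C1=O | intermediate
26 | (4S,6R)-2,2,6-trimethyl-4-{[tri(propan-2-yl)silyl]oxy}cyclohexan-1-one | C[C@@H]1C[C@H](O[Si](C(C)C)(C(C)C)C(C)C)CC(C)(C)C1=O | intermediate
27 | potassium enolate of 26 | CC1=C(O[K])C(C)(C)C[C@@H](O[Si](C(C)C)(C(C)C)C(C)C)C1 | intermediate (not isolated)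
28 | (4S)-2,6,6-trimethyl-4-{[tri(propan-2-yl)silyl]oxy}cyclohex-1-en-1-yl trifluoromethanesulfonate | CC1=C(OS(=O)(=O)C(F)(F)F)C(C)(C)C[C@@H](O[Si](C(C)C)(C(C)C)C(C)C)C1 | intermediate
29 | methyl (4S)-2,6,6-trimethyl-4-{[tri(propan-2-yl)silyl]oxy}cyclohex-1-ene-1-carboxylate | CC1=C(C(=O)OC)C(C)(C)C[C@@H](O[Si](C(C)C)(C(C)C)C(C)C)C1 | intermediate
30 | [(4S)-2,6,6-trimethyl-4-{[tri(propan-2-yl)silyl]oxy}cyclohex-1-en-1-yl]methanol | CC1=C(CO)C(C)(C)C[C@@H](O[Si](C(C)C)(C(C)C)C(C)C)C1 | intermediate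
31 | [(1S,4R,6S)-2,2,6-trimethyl-4-{[tri(propan-2-yl)silyl]oxy}-7-oxabicyclo[4.1.0]heptan-1-yl]methanol | C[C@]12C[C@H](O[Si](C(C)C)(C(C)C)C(C)C)CC(C)(C)[C@@]1(CO)O2 | intermediate
32 | (1R,4R,6S)-2,2,6-trimethyl-4-{[tri(propan-2-yl)silyl]oxy}-7-oxabicyclo[4.1.0]heptane-1-carbaldehyde | C[C@]12C[C@H](O[Si](C(C)C)(C(C)C)C(C)C)CC(C)(C)[C@@]1(C=O)O2 | intermediate
33 | hydrazone of 32 | C[C@]12C[C@H](O[Si](C(C)C)(C(C)C)C(C)C)CC(C)(C)[C@@]1(C=NN)O2 | intermediate (not isolated)
34 | (1S,5R)-1,3,3-trimethyl-2-methylidene-5-{[tri(propan-2-yl)silyl]oxy}cyclohexan-1-ol | C=C1C(C)(C)C[C@@H](O[Si](C(C)C)(C(C)C)C(C)C)C[C@]1(C)O | intermediate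
35 | lithium alkoxide of 34 | C=C1C(C)(C)C[C@@H](O[Si](C(C)C)(C(C)C)C(C)C)C[C@]1(C)O[Li] | intermediate (not isolated)
36 | cuprous alkoxide of 34 | C=C1C(C)(C)C[C@@H](O[Si](C(C)C)(C(C)C)C(C)C)C[C@]1(C)O[Cu] | intermediate (not isolated)
37 | tert-butyl(dimethyl){[(2E,4S)-3-methyl-4-{[(1S,5R)-1,3,3-trimethyl-2-methylidene-5-{[tri(propan-2-yl)silyl]oxy}cyclohexyl]oxy}hexa-2,5-dien-1-yl]oxy}silane | CC(C)(C)[Si](C)(C)OC/C=C(\C)[C@H](C=C)O[C@@]1(C)C[C@H](O[Si](C(C)C)(C(C)C)C(C)C)CC(C)(C)C1=C | intermediate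
38 | tert-butyl(dimethyl){[(2E)-3-[(2S,6R,7aS)-4,4,7a-trimethyl-6-{[tri(propan-2-yl)silyl]oxy}-2,4,5,6,7,7a-hexahydro-1-benzofuran-2-yl]but-2-en-1-yl]oxy}silane | CC(C)(C)[Si](C)(C)OC/C=C(\C)[C@@H]1C=C2C(C)(C)C[C@@H](O[Si](C(C)C)(C(C)C)C(C)C)C[C@]2(C)O1 | intermediate
39 | (2E)-3-[(2S,6R,7aS)-4,4,7a-trimethyl-6-{[tri(propan-2-yl)silyl]oxy}-2,4,5,6,7,7a-hexahydro-1-benzofuran-2-yl]but-2-en-1-ol | OC/C=C(\C)[C@@H]1C=C2C(C)(C)C[C@@H](O[Si](C(C)C)(C(C)C)C(C)C)C[C@]2(C)O1 | intermediate
40 | (2S,6R,7aS)-2-[(2E)-4-bromobut-2-en-2-yl]-4,4,7a-trimethyl-6-{[tri(propan-2-yl)silyl]oxy}-2,4,5,6,7,7a-hexahydro-1-benzofuran | BrC/C=C(\C)[C@@H]1C=C2C(C)(C)C[C@@H](O[Si](C(C)C)(C(C)C)C(C)C)C[C@]2(C)O1 | intermediate (not isolated)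
41 | triphenyl{(2E)-3-[(2S,6R,7aS)-4,4,7a-trimethyl-6-{[tri(propan-2-yl)silyl]oxy}-2,4,5,6,7,7a-hexahydro-1-benzofuran-2-yl]but-2-en-1-yl}phosphonium bromide | [Br-].c1ccccc1[P+](c1ccccc1)(c1ccccc1)C/C=C(\C)[C@@H]1C=C2C(C)(C)C[C@@H](O[Si](C(C)C)(C(C)C)C(C)C)C[C@]2(C)O1 | intermediate
42 | ylide of 41 | c1ccccc1[P+](c1ccccc1)(c1ccccc1)[CH-]/C=C(\C)[C@@H]1C=C2C(C)(C)C[C@@H](O[Si](C(C)C)(C(C)C)C(C)C)C[C@]2(C)O1 | intermediate (not isolated)
43 | (5R,8S,3'R,5'S,8'S)-5,8:5',8'-diepoxy-5,8,5',8'-tetrahydro-3'-{[tri(propan-2-yl)silyl]oxy}-β,β-carotene | CC(/C=C/C=C(\C)[C@@H]1C=C2C(C)(C)CCC[C@@]2(C)O1)=C\C=C\C=C(C)\C=C\C=C(/C)[C@@H]1C=C2C(C)(C)C[C@@H](O[Si](C(C)C)(C(C)C)C(C)C)C[C@]2(C)O1 | intermediate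
44 | (5R,8S,3'R,5'S,8'S)-5,8:5',8'-diepoxy-5,8,5',8'-tetrahydro-β,β-caroten-3'-ol (all-E) | CC(/C=C/C=C(\C)[C@@H]1C=C2C(C)(C)CCC[C@@]2(C)O1)=C\C=C\C=C(C)\C=C\C=C(/C)[C@@H]1C=C2C(C)(C)C[C@@H](O)C[C@]2(C)O1 | target

**Step count**

Total: 28 steps. Longest linear sequence: 15 steps (23 to 44, steps 14–28).

**Steps most likely to fail**

1. Step 10 (the same reaction is run again in step 24). What may go wrong: the alkylidene at C7 fails to engage the C6 methylene, which sits between two fully substituted carbons, so that migration of the C7 double bond to the enol ether and dimerisation at C7 take over. The fallback gives up metathesis and closes the same ring through its C8–O bond by the acid-promoted epoxide-to-furanoid rearrangement. It sets out from epoxy aldehyde 10, which is condensed with triethyl 3-methyl-4-phosphonocrotonate (Horner–Wadsworth–Emmons, LiN(SiMe3)2, THF) to ethyl (2E,4E)-3-methyl-5-[(1S,6R)-2,2,6-trimethyl-7-oxabicyclo[4.1.0]heptan-1-yl]penta-2,4-dienoate F1. This is reduced with i-Bu2AlH to (2E,4E)-3-methyl-5-[(1S,6R)-2,2,6-trimethyl-7-oxabicyclo[4.1.0]heptan-1-yl]penta-2,4-dien-1-ol F2. A trace of pyridinium p-toluenesulfonate in CH2Cl2 at 0 °C then ionises the C6–O bond to a pentadienyl cation that the C5 oxygen captures at C8. C5 is retained, but both C8 epimers would form and the 8S isomer has to be separated; it comes back to the route at alcohol 17.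

2. Step 9 (the same reaction is run again in step 23). What may go wrong: the hindered tertiary cuprous alkoxide attacks the allyliridium intermediate too slowly, so that attack by released tert-butoxide, attack at the CH2 terminus or loss of facial control at C8 compete; the sense of induction is also an assumption. The fallback sets C8 beforehand and transfers it stereospecifically by rhodium catalysis. It sets out from dienol 5, which is epoxidised (Ti(OiPr)4, D-(−)-diethyl tartrate, t-BuOOH) to [(2R,3R)-3-[(2E)-4-{[tert-butyl(dimethyl)silyl]oxy}but-2-en-2-yl]oxiran-2-yl]methanol F3. Iodination (I2, PPh3, imidazole) gives (2S,3R)-2-(iodomethyl)-3-[(2E)-4-{[tert-butyl(dimethyl)silyl]oxy}but-2-en-2-yl]oxirane F4, and reductive opening with zinc dust in ethanol gives (3S,4E)-6-{[tert-butyl(dimethyl)silyl]oxy}-4-methylhexa-1,4-dien-3-ol F5. Acylation (n-BuLi, Boc2O) gives tert-butyl (3S,4E)-6-{[tert-butyl(dimethyl)silyl]oxy}-4-methylhexa-1,4-dien-3-yl carbonate F6. This branched carbonate is substituted by cuprous alkoxide 14 (made from 12 as in step 9) with RhCl(PPh3)3 and P(OMe)3 in THF, a reaction that goes with net retention at C8 and without allylic transposition; it comes back to the route at ether 15.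

3. Step 8 (the same reaction is run again in step 22). What may go wrong: the hydrazone of the hindered epoxy aldehyde is diverted into azine formation or reduction before the diazene fragments, so that little transposed alcohol is formed. The fallback replaces the ionic transposition by a radical one and sets out from epoxy alcohol 9. This is acylated with 1,1'-thiocarbonyldiimidazole to O-{[(1R,6R)-2,2,6-trimethyl-7-oxabicyclo[4.1.0]heptan-1-yl]methyl} 1H-imidazole-1-carbothioate F7. Treatment with Bu3SnH and AIBN in refluxing benzene generates the primary carbinyl radical, which opens the epoxide at C6–O; the tertiary alkoxy radical is reduced by the stannane and the sequence comes back to the route at alcohol 12.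

**Further compounds**

F1 | step 10 | ethyl (2E,4E)-3-methyl-5-[(1S,6R)-2,2,6-trimethyl-7-oxabicyclo[4.1.0]heptan-1-yl]penta-2,4-dienoate | C[C@@]12CCCC(C)(C)[C@]1(/C=C/C(C)=C/C(=O)OCC)O2
F2 | step 10 | (2E,4E)-3-methyl-5-[(1S,6R)-2,2,6-trimethyl-7-oxabicyclo[4.1.0]heptan-1-yl]penta-2,4-dien-1-ol | C[C@@]12CCCC(C)(C)[C@]1(/C=C/C(C)=C/CO)O2
F3 | step 9 | [(2R,3R)-3-[(2E)-4-{[tert-butyl(dimethyl)silyl]oxy}but-2-en-2-yl]oxiran-2-yl]methanol | OC[C@H]1O[C@@H]1/C(C)=C/CO[Si](C)(C)C(C)(C)C
F4 | step 9 | (2S,3R)-2-(iodomethyl)-3-[(2E)-4-{[tert-butyl(dimethyl)silyl]oxy}but-2-en-2-yl]oxirane | IC[C@H]1O[C@@H]1/C(C)=C/CO[Si](C)(C)C(C)(C)C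
F5 | step 9 | (3S,4E)-6-{[tert-butyl(dimethyl)silyl]oxy}-4-methylhexa-1,4-dien-3-ol | C=C[C@H](O)/C(C)=C/CO[Si](C)(C)C(C)(C)C
F6 | step 9 | tert-butyl (3S,4E)-6-{[tert-butyl(dimethyl)silyl]oxy}-4-methylhexa-1,4-dien-3-yl carbonate | C=C[C@H](OC(=O)OC(C)(C)C)/C(C)=C/CO[Si](C)(C)C(C)(C)C
F7 | step 8 | O-{[(1R,6R)-2,2,6-trimethyl-7-oxabicyclo[4.1.0]heptan-1-yl]methyl} 1H-imidazole-1-carbothioate | C[C@@]12CCCC(C)(C)[C@]1(COC(=S)n1ccnc1)O2
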